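**Retrosynthetic overview**
1. Target ⇐ O‑debenzylation; tetrahydrofuran ring B ⇐ attack of the C7' hydroxyl on a primary C9 mesylate of a triol (C7'–O bond never broken, endo aryl kept) ⇐ hydride opening of a bicyclic hydroxy lactone.
2. Ring A ⇐ invertive 5‑endo opening of a benzylic spiro‑epoxide by the C9' hydroxyl ⇐ epoxidation of an (E)‑α‑benzylidene‑γ‑butyrolactone ⇐ aldol condensation of a cis‑lactone with O‑benzylvanillin.
3. Key C8'–C7' bond ⇐ carbene‑generated homoenolate of (E)‑4‑silyloxybut‑2‑enal (nucleophilic β‑carbon) + O‑benzylvanillin, giving the cis‑β,γ‑disubstituted γ‑butyrolactone directly.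
4. Enal ⇐ cross‑metathesis of an allyl silyl ether with crotonaldehyde.
5. Ring order: γ‑lactone (precursor of ring B) → tetrahydrofuran ring A → lactone opened and re‑closed as tetrahydrofuran ring B.

Locants: lignan numbering is used for the skeleton (C7/C7' benzylic, C8/C8' ring fusion, C9/C9' OCH2; C8 bears the OH). The target is the (7R,8S,7'R,8'R) isomer: aryl on C7 exo (cis to 8‑OH), aryl on C7' endo (cis to C9').
Assumption: the sense of induction of the triazolium catalyst in the annulation step is settled in a pilot run, and the commercial antipode that gives the (4R,5R)‑lactone is used.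

Step 1
Reactants: 1 allyl tert‑butyldimethylsilyl ether; 2 (E)‑crotonaldehyde
Product: 3 (E)‑4‑[(tert‑butyldimethylsilyl)oxy]but‑2‑enal
Conditions: second‑generation Hoveyda–Grubbs catalyst (C31H38Cl2N2ORu, 2 mol%), crotonaldehyde in threefold excess, CH2Cl2, 40 °C
Reagents that add atoms: none
Why: Olefin cross‑metathesis between an allyl ether and an enal partner gives the conjugated aldehyde as the thermodynamically favoured E isomer, with propene leaving as gas.

Step 2
Reactants: 3 (E)‑γ‑(tert‑butyldimethylsilyloxy)crotonaldehyde; 4 O‑benzylvanillin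
Product: 5 (4R,5R)‑5‑[4‑(benzyloxy)‑3‑methoxyphenyl]‑4‑{[(tert‑butyldimethylsilyl)oxy]methyl}oxolan‑2‑one (4,5‑cis)
Conditions: enantiopure 2‑mesityl‑5a,10b‑dihydro‑4H,6H‑indeno[2,1‑b][1,2,4]triazolo[4,3‑d][1,4]oxazin‑2‑ium chloride (C21H22ClN3O, 10 mol%), DBU (15 mol%), Ti(OiPr)4 (20 mol%), CH2Cl2, 0 °C → rt, enal added by syringe pump to a twofold excess of the aldehyde; cis isomer purified on silica
Reagents that add atoms: none
Why: Proposed new method: the carbene adds to the formyl group of the enal and makes its β‑carbon (C8') nucleophilic (homoenolate reactivity, carbene‑catalysed enal–aldehyde γ‑butyrolactone annulation), this carbon attacks the Ti(OiPr)4‑activated carbonyl of the aryl aldehyde through a closed titanium‑bridged transition state that places aryl and CH2OTBS cis, and the new alkoxide lactonises onto the activated acyl carbon and regenerates the carbene, so the step is a pure addition in which every atom of both aldehydes ends up in the lactone and C8' and C7' are set together, with the chiral triazolium fixing them as (4R,5R); the closest known chemistry is the racemic cis‑selective imidazolylidene‑catalysed annulation of enals with aryl aldehydes and the highly enantioselective aminoindanol‑triazolium/Ti(OiPr)4 or LiCl homoenolate annulations of enals with chalcones and isatins, whereas high ee with a simple electron‑rich benzaldehyde is still unproven.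

Step 3
Reactants: 5 cis‑(R,R)‑γ‑aryl‑β‑(silyloxymethyl)‑γ‑butyrolactone; 4 O‑benzylvanillin
Product: 8 (3E,4R,5R)‑3‑[4‑(benzyloxy)‑3‑methoxybenzylidene]‑5‑[4‑(benzyloxy)‑3‑methoxyphenyl]‑4‑{[(tert‑butyldimethylsilyl)oxy]methyl}oxolan‑2‑one, via aldol adduct 6 (not isolated), via aldol mesylate 7 (not isolated)
Conditions: LiN(SiMe3)2, THF, −78 °C; aldehyde added; MsCl, −78 → 0 °C; DBU, 0 °C → rt (short)
Reagents that add atoms: none
Why: Aldol condensation (lithium enolate addition to the aldehyde, O‑mesylation, E1cB elimination) gives the conjugated E‑alkene as the thermodynamic product, creates no lasting stereocenter, and the brief mild‑base exposure leaves the γ‑stereocenter C8' untouched.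

Step 4
Reactants: 8 (E)‑α‑benzylidene lactone
Product: 9 (2S,3R,6R,7R)‑2,6‑bis[4‑(benzyloxy)‑3‑methoxyphenyl]‑7‑{[(tert‑butyldimethylsilyl)oxy]methyl}‑1,5‑dioxaspiro[2.4]heptan‑4‑one
Conditions: dimethyldioxirane (ca. 0.08 M in acetone, 2–3 equiv), CH2Cl2, 0 °C → rt
Reagents that add atoms: dimethyldioxirane CC1(C)OO1
Why: Concerted, stereospecific dioxirane epoxidation occurs on the alkene face opposite the cis‑disposed CH2OTBS and aryl groups, which sets C8 (oxygen anti to C9') and, through the E geometry, C7 as S.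

Step 5
Reactants: 9 spiro‑epoxy lactone
Product: 11 (3R,3aR,6R,6aR)‑3,6‑bis[4‑(benzyloxy)‑3‑methoxyphenyl]‑6a‑hydroxytetrahydro‑1H,3H‑furo[3,4‑c]furan‑1‑one, via epoxy alcohol 10 (not isolated)
Conditions: Bu4NF/AcOH (1:1), THF, 0 °C → rt; then (+)‑10‑camphorsulfonic acid (10 mol%), CH2Cl2, 0 °C → rt
Reagents that add atoms: none
Why: Buffered fluoride desilylation frees the C9' hydroxyl without forming a free alkoxide that could migrate the lactone acyl group, and under mild acid this hydroxyl opens the 4‑aryl‑3,4‑epoxy alcohol at the benzylic carbon C7 (5‑endo epoxide opening, strain‑driven, inversion S → R), closing ring A cis‑fused with the aryl exo and the epoxide oxygen left as the tertiary 8‑OH, while any cationic leakage also leads to exo because the endo face is blocked by the C7' aryl.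

Step 6
Reactants: 11 bicyclic hydroxy lactone
Product: 12 (2R,3S,4R)‑2‑[4‑(benzyloxy)‑3‑methoxyphenyl]‑4‑{(R)‑[4‑(benzyloxy)‑3‑methoxyphenyl](hydroxy)methyl}‑3‑(hydroxymethyl)oxolan‑3‑ol
Conditions: LiAlH4, THF, 0 °C
Reagents that add atoms: none
Why: Hydride reduction of the lactone to the diol touches no stereocenter and leaves the benzyl ethers and ring A intact.

Step 7
Reactants: 12 triol
Product: 14 (3R,3aS,6R,6aR)‑3,6‑bis[4‑(benzyloxy)‑3‑methoxyphenyl]tetrahydro‑1H,3H‑furo[3,4‑c]furan‑3a(4H)‑ol, via primary mesylate 13 (not isolated)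
Conditions: MsCl (1.05 equiv), pyridine, 0 °C → 40 °C
Reagents that add atoms: none
Why: Selective sulfonylation of the primary C9 hydroxyl is followed by intramolecular Williamson‑type 5‑exo‑tet displacement by the benzylic C7' hydroxyl under non‑acidic conditions, so the C7'–O bond is never broken and the endo aryl (7'R) is retained.

Step 8
Reactants: 14 bis(benzyl ether) of the target
Product: 15 (3R,3aS,6R,6aR)‑3,6‑bis(4‑hydroxy‑3‑methoxyphenyl)tetrahydro‑1H,3H‑furo[3,4‑c]furan‑3a(4H)‑ol (target)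
Conditions: H2 (1 atm), Pd/C (10 wt%), EtOAc, rt, stopped at full debenzylation
Reagents that add atoms: none
Why: Catalytic hydrogenolysis cleaves the two aryl benzyl ethers much faster than the cyclic benzylic C–O bonds of the furofuran in a neutral, non‑protic solvent, and no stereocenter is affected.

**Compound list**
1 | allyloxy(tert‑butyl)dimethylsilane | C=CCO[Si](C)(C)C(C)(C)C | starting material
2 | (E)‑but‑2‑enal (crotonaldehyde) | C/C=C/C=O | starting material
3 | (E)‑4‑[(tert‑butyldimethylsilyl)oxy]but‑2‑enal | O=C/C=C/CO[Si](C)(C)C(C)(C)C | intermediate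
4 | 4‑(benzyloxy)‑3‑methoxybenzaldehyde (O‑benzylvanillin) | COc1cc(C=O)ccc1OCc1ccccc1 | starting material
5 | (4R,5R)‑5‑[4‑(benzyloxy)‑3‑methoxyphenyl]‑4‑{[(tert‑butyldimethylsilyl)oxy]methyl}oxolan‑2‑one (4,5‑cis) | O=C1C[C@H](CO[Si](C)(C)C(C)(C)C)[C@H](c2ccc(OCc3ccccc3)c(OC)c2)O1 | intermediate
6 | aldol adduct (not isolated; lithium alkoxide in the flask): (4R,5R)‑5‑aryl‑3‑[aryl(hydroxy)methyl]‑4‑(silyloxymethyl)oxolan‑2‑one, aryl = 4‑(benzyloxy)‑3‑methoxyphenyl, diastereomer mixture at C3 and the carbinol carbon | O=C1C(C(O)c2ccc(OCc3ccccc3)c(OC)c2)[C@H](CO[Si](C)(C)C(C)(C)C)[C@H](c2ccc(OCc3ccccc3)c(OC)c2)O1 | intermediate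
7 | aldol mesylate (not isolated): methanesulfonate of 6 at the benzylic oxygen | O=C1C(C(OS(C)(=O)=O)c2ccc(OCc3ccccc3)c(OC)c2)[C@H](CO[Si](C)(C)C(C)(C)C)[C@H](c2ccc(OCc3ccccc3)c(OC)c2)O1 | intermediate
8 | (3E,4R,5R)‑3‑[4‑(benzyloxy)‑3‑methoxybenzylidene]‑5‑[4‑(benzyloxy)‑3‑methoxyphenyl]‑4‑{[(tert‑butyldimethylsilyl)oxy]methyl}oxolan‑2‑one | O=C1/C(=C/c2ccc(OCc3ccccc3)c(OC)c2)[C@H](CO[Si](C)(C)C(C)(C)C)[C@H](c2ccc(OCc3ccccc3)c(OC)c2)O1 | intermediate
9 | (2S,3R,6R,7R)‑2,6‑bis[4‑(benzyloxy)‑3‑methoxyphenyl]‑7‑{[(tert‑butyldimethylsilyl)oxy]methyl}‑1,5‑dioxaspiro[2.4]heptan‑4‑one (epoxide oxygen anti to CH2OTBS) | O=C1[C@@]2(O[C@H]2c3ccc(OCc4ccccc4)c(OC)c3)[C@H](CO[Si](C)(C)C(C)(C)C)[C@H](c3ccc(OCc4ccccc4)c(OC)c3)O1 | intermediate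
10 | epoxy alcohol (not isolated): (2S,3R,6R,7R)‑2,6‑bis[4‑(benzyloxy)‑3‑methoxyphenyl]‑7‑(hydroxymethyl)‑1,5‑dioxaspiro[2.4]heptan‑4‑one | O=C1[C@@]2(O[C@H]2c3ccc(OCc4ccccc4)c(OC)c3)[C@H](CO)[C@H](c3ccc(OCc4ccccc4)c(OC)c3)O1 | intermediate
11 | (3R,3aR,6R,6aR)‑3,6‑bis[4‑(benzyloxy)‑3‑methoxyphenyl]‑6a‑hydroxytetrahydro‑1H,3H‑furo[3,4‑c]furan‑1‑one (cis‑fused; 6‑aryl exo, 3‑aryl endo) | COc1cc([C@H]2OC[C@@H]3[C@H](c4ccc(OCc5ccccc5)c(OC)c4)OC(=O)[C@]23O)ccc1OCc1ccccc1 | intermediate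
12 | (2R,3S,4R)‑2‑[4‑(benzyloxy)‑3‑methoxyphenyl]‑4‑{(R)‑[4‑(benzyloxy)‑3‑methoxyphenyl](hydroxy)methyl}‑3‑(hydroxymethyl)oxolan‑3‑ol | COc1cc([C@H]2OC[C@H]([C@@H](O)c3ccc(OCc4ccccc4)c(OC)c3)[C@@]2(CO)O)ccc1OCc1ccccc1 | intermediate
13 | primary mesylate (not isolated): 12 with the 3‑CH2OH converted to CH2OSO2CH3 | COc1cc([C@H]2OC[C@H]([C@@H](O)c3ccc(OCc4ccccc4)c(OC)c3)[C@@]2(COS(C)(=O)=O)O)ccc1OCc1ccccc1 | intermediate
14 | (3R,3aS,6R,6aR)‑3,6‑bis[4‑(benzyloxy)‑3‑methoxyphenyl]tetrahydro‑1H,3H‑furo[3,4‑c]furan‑3a(4H)‑ol | COc1cc([C@H]2OC[C@@H]3[C@H](c4ccc(OCc5ccccc5)c(OC)c4)OC[C@]23O)ccc1OCc1ccccc1 | intermediate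
15 | (3R,3aS,6R,6aR)‑3,6‑bis(4‑hydroxy‑3‑methoxyphenyl)tetrahydro‑1H,3H‑furo[3,4‑c]furan‑3a(4H)‑ol; (7R,8S,7'R,8'R) in lignan numbering, C7 aryl exo, C7' aryl endo | COc1cc([C@H]2OC[C@@H]3[C@H](c4ccc(O)c(OC)c4)OC[C@]23O)ccc1O | target

**Step count**
Total: 8 steps. Longest linear sequence: 8 steps (1 + 2 → 15; aldehyde 4 enters in steps 2 and 3).

**Steps most likely to fail and fallbacks**

Step 2 (electron‑rich aldehyde as homoenolate acceptor, enal self‑annulation, unproven ee). The fallback sets out from 3 and 4 and comes back at 5. The annulation is run under the established achiral conditions (1,3‑bis(2,4,6‑trimethylphenyl)imidazolium chloride, C21H25ClN2, 8 mol%; DBU 7 mol%; THF/t‑BuOH 10:1; rt). This gives the racemic cis‑lactone, that is 5 together with its mirror image (4S,5S)‑5‑[4‑(benzyloxy)‑3‑methoxyphenyl]‑4‑{[(tert‑butyldimethylsilyl)oxy]methyl}oxolan‑2‑one F1. The cis racemate is freed from the trans isomer on silica and resolved by preparative chromatography on a chiral stationary phase (amylose tris(3,5‑dimethylphenylcarbamate)). F1 is discarded and 5 re‑enters at step 3, so absolute configuration comes from resolution instead of from the catalyst.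

Step 5 (the epoxide may rearrange by acyl or alkyl shift, open sluggishly in the 5‑endo mode, or the freed hydroxyl may migrate the lactone acyl group). The fallback sets out from 8 and comes back at 11. Compound 8 is dihydroxylated (OsO4 cat., N‑methylmorpholine N‑oxide, acetone/H2O, rt) on the face anti to CH2OTBS and aryl to give (3R,4R,5R)‑5‑[4‑(benzyloxy)‑3‑methoxyphenyl]‑3‑{(S)‑[4‑(benzyloxy)‑3‑methoxyphenyl](hydroxy)methyl}‑4‑{[(tert‑butyldimethylsilyl)oxy]methyl}‑3‑hydroxyoxolan‑2‑one F2. Camphorsulfonic acid in MeOH removes the silyl group to give (3R,4R,5R)‑5‑[4‑(benzyloxy)‑3‑methoxyphenyl]‑3‑{(S)‑[4‑(benzyloxy)‑3‑methoxyphenyl](hydroxy)methyl}‑3‑hydroxy‑4‑(hydroxymethyl)oxolan‑2‑one F3. BF3·OEt2 in CH2Cl2 at −40 °C then ionises the benzylic C7 hydroxyl, and the C9' hydroxyl closes ring A on the planar cation. Only the exo‑aryl product can form without clashing with the endo aryl on C7', so 11 results. The risk in this variant is epimerisation at C7' if the acid is too strong.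

Step 7 (competing sulfonylation of the benzylic hydroxyl, or epoxide formation from the tertiary hydroxyl). The fallback sets out from 11 and comes back at 14, replacing steps 6 and 7. Compound 11 is reduced with i‑Bu2AlH (CH2Cl2, −78 °C) to the lactol (3R,3aR,6R,6aR)‑3,6‑bis[4‑(benzyloxy)‑3‑methoxyphenyl]tetrahydro‑1H,3H‑furo[3,4‑c]furan‑1,6a‑diol F4 (anomer mixture at C1). The anomeric hydroxyl is then removed with Et3SiH/BF3·OEt2 (CH2Cl2, −78 °C) through the ring B oxocarbenium ion to give 14. At this temperature the benzylic C7'–O bond is not ionised.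

**Further compounds**
F1 | step 2 | (4S,5S)‑5‑[4‑(benzyloxy)‑3‑methoxyphenyl]‑4‑{[(tert‑butyldimethylsilyl)oxy]methyl}oxolan‑2‑one (enantiomer of 5) | O=C1C[C@@H](CO[Si](C)(C)C(C)(C)C)[C@@H](c2ccc(OCc3ccccc3)c(OC)c2)O1
F2 | step 5 | (3R,4R,5R)‑5‑[4‑(benzyloxy)‑3‑methoxyphenyl]‑3‑{(S)‑[4‑(benzyloxy)‑3‑methoxyphenyl](hydroxy)methyl}‑4‑{[(tert‑butyldimethylsilyl)oxy]methyl}‑3‑hydroxyoxolan‑2‑one | O=C1[C@](O)([C@@H](O)c2ccc(OCc3ccccc3)c(OC)c2)[C@H](CO[Si](C)(C)C(C)(C)C)[C@H](c2ccc(OCc3ccccc3)c(OC)c2)O1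
F3 | step 5 | (3R,4R,5R)‑5‑[4‑(benzyloxy)‑3‑methoxyphenyl]‑3‑{(S)‑[4‑(benzyloxy)‑3‑methoxyphenyl](hydroxy)methyl}‑3‑hydroxy‑4‑(hydroxymethyl)oxolan‑2‑one | O=C1[C@](O)([C@@H](O)c2ccc(OCc3ccccc3)c(OC)c2)[C@H](CO)[C@H](c2ccc(OCc3ccccc3)c(OC)c2)O1
F4 | step 7 | (3R,3aR,6R,6aR)‑3,6‑bis[4‑(benzyloxy)‑3‑methoxyphenyl]tetrahydro‑1H,3H‑furo[3,4‑c]furan‑1,6a‑diol (anomer mixture at C1) | COc1cc([C@H]2OC[C@@H]3[C@H](c4ccc(OCc5ccccc5)c(OC)c4)OC(O)[C@]23O)ccc1OCc1ccccc1
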